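Everything rests on opening the dihydrobenzofuran at C2–O1. This benzylic bond lies para to O4 of the syringyl ring on C2 (ring C), so C2 can pass through a p-quinone methide. In the key step mild acid ionises diol derivative 16 (free phenols on ring C and on the bromoguaiacyl ring D, primary alcohol as TBDPS ether, C3 set by an Evans aldol) and the ring D phenol closes the furan ring trans: one ring, the C2–O1 bond and the C2 centre in one operation. The ring C phenol then carries two Evans aryloxyacetyl aldols, each inverted at the benzylic carbon to the erythro series; a Suzuki coupling installs the enal.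

Key step: step 10

Remarks
- Ring letters: A = terminal guaiacyl ring, B = central syringyl ring, C = syringyl ring on C2, D = benzo ring of the dihydrobenzofuran (atoms O1, C2, C3).
- Assumption on the chemistry: both arylglycerol β-aryl ether units of the target are (1R,2S), the erythro series. A boron aldol of an aryloxyacetyl oxazolidinone gives the threo (syn) adduct, so each unit is inverted at its benzylic carbon by a Mitsunobu step.
- Abbreviations: TBDPS = tert-butyldiphenylsilyl, TBS = tert-butyldimethylsilyl, Piv = pivaloyl, ArCD-oxy = 4-[(2R,3S)-5-bromo-3-(TBDPS-oxymethyl)-7-methoxy-2,3-dihydrobenzofuran-2-yl]-2,6-dimethoxyphenoxy (the ring C oxygen of 18).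
- Reagents named on the Conditions lines are taken as purchased.

Step 1
Reactants: 1 5-bromo-2-hydroxy-3-methoxybenzaldehyde
Product: 2 2-(allyloxy)-5-bromo-3-methoxybenzaldehyde
Conditions: allyl bromide, K2CO3, DMF, rt
Reagents that add atoms: allyl bromide, C=CCBr
Why: Williamson ether synthesis; the allyl ether masks the ring D phenol through the basic and Lewis acidic steps and can later be removed without touching the aryl bromide.

Step 2
Reactants: 2 2-(allyloxy)-5-bromo-3-methoxybenzaldehyde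
Product: 3 1-(allyloxy)-4-bromo-2-methoxy-6-(2-methoxyethenyl)benzene (E/Z mixture)
Conditions: MeOCH2PPh3Cl, KOtBu, THF, 0 °C to rt
Reagents that add atoms: (methoxymethyl)triphenylphosphonium chloride, COC[P+](c1ccccc1)(c1ccccc1)c1ccccc1.[Cl-]
Why: Wittig methoxymethylenation adds the one carbon needed for the arylacetic acid; the alkene geometry is irrelevant.

Step 3
Reactants: 3 1-(allyloxy)-4-bromo-2-methoxy-6-(2-methoxyethenyl)benzene
Product: 5 2-[2-(allyloxy)-5-bromo-3-methoxyphenyl]acetic acid, via arylacetaldehyde 4 (not isolated)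
Conditions: aq. HCl (2 M, cat.), THF, 50 °C; then t-BuOH, NaH2PO4, 2-methyl-2-butene, NaClO2, 0 °C to rt
Reagents that add atoms: water, O; sodium chlorite, [Na+].[O-]Cl=O
Why: Acid hydrolysis of the enol ether followed by Pinnick oxidation of the crude enolisable aldehyde; with hypochlorite scavenged, chlorite should leave the allyl ether and the aryl bromide alone.

Step 4
Reactants: 5 2-[2-(allyloxy)-5-bromo-3-methoxyphenyl]acetic acid; 6 (R)-4-benzyloxazolidin-2-one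
Product: 8 (R)-3-{[2-(allyloxy)-5-bromo-3-methoxyphenyl]acetyl}-4-benzyloxazolidin-2-one, via mixed pivalic anhydride 7 (not isolated)
Conditions: PivCl, Et3N, THF, −20 °C; then LiCl, 6, −20 °C to rt
Reagents that add atoms: none
Why: N-acylation of the oxazolidinone through the mixed anhydride (LiCl/Et3N protocol), which is attacked at the less hindered arylacetyl carbonyl.

Step 5
Reactants: 9 syringaldehyde
Product: 10 4-formyl-2,6-dimethoxyphenyl pivalate
Conditions: PivCl, Et3N, DMAP (cat.), CH2Cl2, 0 °C to rt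
Reagents that add atoms: pivaloyl chloride, CC(C)(C)C(Cl)=O
Why: Phenol acylation; the pivalate survives the boron aldol and Mitsunobu steps, makes the aryl ring electron-poor and is cleaved by LiBH4 together with the auxiliary.

Step 6
Reactants: 8 (R)-3-{[2-(allyloxy)-5-bromo-3-methoxyphenyl]acetyl}-4-benzyloxazolidin-2-one; 10 4-formyl-2,6-dimethoxyphenyl pivalate
Product: 13 (R)-4-benzyl-3-[(2R,3R)-2-(2-allyloxy-5-bromo-3-methoxyphenyl)-3-hydroxy-3-(3,5-dimethoxy-4-pivaloyloxyphenyl)propanoyl]oxazolidin-2-one, via dibutylboron enolate 11 (not isolated), via dibutylboron aldolate 12 (not isolated)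
Conditions: Bu2BOTf, iPr2NEt, CH2Cl2, −78 to 0 °C; 10, −78 to 0 °C; then pH 7 phosphate buffer, MeOH, H2O2, 0 °C
Reagents that add atoms: none
Why: Evans syn aldol: the (Z)-boron enolate reacts through a Zimmerman–Traxler chair on the face away from the benzyl group of the (R)-auxiliary, setting C2 (R here, the future C3 of the dihydrobenzofuran) and the carbinol C3 (R), whose configuration is erased in step 10.

Step 7
Reactants: 13 syn-aldol adduct
Product: 14 4-[(1R,2S)-2-(2-allyloxy-5-bromo-3-methoxyphenyl)-1,3-dihydroxypropyl]-2,6-dimethoxyphenol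
Conditions: LiBH4, MeOH, THF, 0 °C to rt
Reagents that add atoms: none
Why: Reductive cleavage of the N-acyl oxazolidinone to the primary alcohol with recovery of 6, the aryl pivalate being cleaved in the same operation; no stereocentre is touched (C2 is named S only because CH2OH now ranks below the carbinol carbon).

Step 8
Reactants: 14 4-[(1R,2S)-2-(2-allyloxy-5-bromo-3-methoxyphenyl)-1,3-dihydroxypropyl]-2,6-dimethoxyphenol
Product: 15 4-[(1R,2S)-2-(2-allyloxy-5-bromo-3-methoxyphenyl)-3-(TBDPS-oxy)-1-hydroxypropyl]-2,6-dimethoxyphenol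
Conditions: TBDPSCl, imidazole, DMF, 0 °C
Reagents that add atoms: tert-butyl(chloro)diphenylsilane, CC(C)(C)[Si](Cl)(c1ccccc1)c1ccccc1
Why: Selective silylation of the primary alcohol over the secondary benzylic alcohol and the hindered 2,6-dimethoxyphenol; any aryl silyl ether formed would be cleaved by K2CO3/MeOH in step 9.

Step 9
Reactants: 15 primary TBDPS ether
Product: 16 4-[(1R,2S)-2-(5-bromo-2-hydroxy-3-methoxyphenyl)-3-(TBDPS-oxy)-1-hydroxypropyl]-2,6-dimethoxyphenol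
Conditions: Pd(PPh3)4 (cat.), K2CO3, MeOH, rt
Reagents that add atoms: none
Why: Tsuji–Trost deallylation of the aryl allyl ether with methanol as allyl acceptor; at room temperature the electron-rich aryl bromide should not add to zerovalent palladium.

Step 10
Reactants: 16 4-[(1R,2S)-2-(5-bromo-2-hydroxy-3-methoxyphenyl)-3-(TBDPS-oxy)-1-hydroxypropyl]-2,6-dimethoxyphenol
Product: 18 4-[(2R,3S)-5-bromo-3-(TBDPS-oxymethyl)-7-methoxy-2,3-dihydrobenzofuran-2-yl]-2,6-dimethoxyphenol, via p-quinone methide 17 (not isolated)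
Conditions: p-TsOH·H2O (10 mol%), CH2Cl2 (0.01 M), 0 °C to rt
Reagents that add atoms: none
Why: Protonation of the benzylic hydroxyl at C1, which is para to the free O4–H of ring C, and loss of water give p-quinone methide 17, so the C1 configuration of 16 is erased; the ortho phenol of ring D then adds to the methide carbon and ring C rearomatises. This is the known acid-mediated cyclisation of 1-aryl-2-(2-hydroxyaryl)propan-1-ols to 2-aryl-2,3-dihydrobenzofurans through p-quinone methides. The dihydrofuran ring closes by a 5-exo-trig oxa-conjugate addition that forms the C2–O1 bond. The new C2 centre is controlled by the existing C3 centre (S): the phenol attacks the methide face that places the aryl group trans to CH2OTBDPS, and because the ring C phenol stays free the closure is reversible under acid, so any cis isomer should drain to the trans (2R,3S) product. The step needs ionisation at C1 only and O- rather than C-attack: C1 is the only p-hydroxybenzylic alcohol, the primary alcohol is masked as its silyl ether, and the positions ortho and para to the ring D phenol are substituted.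

Step 11
Reactants: 6 (R)-4-benzyloxazolidin-2-one
Product: 20 (R)-4-benzyl-3-(bromoacetyl)oxazolidin-2-one, via N-lithio oxazolidinone 19 (not isolated)
Conditions: n-BuLi, THF, −78 °C; then BrCH2COBr, −78 to 0 °C
Reagents that add atoms: bromoacetyl bromide, BrCC(Br)=O
Why: N-acylation of the lithiated oxazolidinone; the acyl bromide reacts at the acyl carbon far faster than at the CH2Br carbon.

Step 12
Reactants: 18 dihydrobenzofuran phenol; 20 (R)-4-benzyl-3-(bromoacetyl)oxazolidin-2-one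
Product: 21 (R)-4-benzyl-3-[(ArCD-oxy)acetyl]oxazolidin-2-one
Conditions: K2CO3, acetone, rt to 40 °C
Reagents that add atoms: none
Why: Williamson ether synthesis on an α-bromo imide, a very reactive SN2 electrophile that offsets the hindered 2,6-dimethoxyphenoxide; alkylation also locks the ring C oxygen, so C2 can no longer open through a quinone methide.

Step 13
Reactants: 21 (R)-4-benzyl-3-[(ArCD-oxy)acetyl]oxazolidin-2-one; 10 4-formyl-2,6-dimethoxyphenyl pivalate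
Product: 24 (R)-4-benzyl-3-[(2R,3S)-2-(ArCD-oxy)-3-hydroxy-3-(3,5-dimethoxy-4-pivaloyloxyphenyl)propanoyl]oxazolidin-2-one, via dibutylboron enolate 22 (not isolated), via dibutylboron aldolate 23 (not isolated)
Conditions: Bu2BOTf, iPr2NEt, CH2Cl2, −78 to 0 °C; 10, −78 to 0 °C; then pH 7 phosphate buffer, MeOH, H2O2, 0 °C
Reagents that add atoms: none
Why: Evans syn aldol of an aryloxyacetyl imide: the (Z)-boron enolate and the (R)-auxiliary set the ether carbon (2R, which becomes the S β-carbon after reduction) and give the threo carbinol (3S), the epimer of the target at that carbon.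

Step 14
Reactants: 24 threo aldol adduct
Product: 25 (R)-4-benzyl-3-[(2R,3R)-2-(ArCD-oxy)-3-(chloroacetoxy)-3-(3,5-dimethoxy-4-pivaloyloxyphenyl)propanoyl]oxazolidin-2-one
Conditions: ClCH2CO2H, PPh3, DIAD, THF, 0 °C to rt
Reagents that add atoms: chloroacetic acid, OC(=O)CCl
Why: Mitsunobu esterification: SN2 displacement of the alkoxyphosphonium by chloroacetate inverts the benzylic carbinol (3S to 3R) into the erythro series, and the pivaloyloxyaryl ring with the flanking acyl and aryloxy groups disfavours ionisation.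

Step 15
Reactants: 25 erythro chloroacetate
Product: 26 (1R,2S)-2-(ArCD-oxy)-1-(4-hydroxy-3,5-dimethoxyphenyl)propane-1,3-diol
Conditions: LiBH4, MeOH, THF, −20 °C to rt
Reagents that add atoms: none
Why: Hydride reduction: the chloroacetate should be cleaved first, the imide reduced to the primary alcohol with release of 6 and the hindered aryl pivalate cleaved last, so the phenoxide only appears when the benzylic oxygen is already an alkoxide; no stereocentre changes.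

Step 16
Reactants: 26 erythro phenol diol; 20 (R)-4-benzyl-3-(bromoacetyl)oxazolidin-2-one
Product: 27 (R)-4-benzyl-3-{[4-((1R,2S)-2-(ArCD-oxy)-1,3-dihydroxypropyl)-2,6-dimethoxyphenoxy]acetyl}oxazolidin-2-one
Conditions: K2CO3, acetone, rt
Reagents that add atoms: none
Why: Chemoselective Williamson O-alkylation of the phenol (carbonate does not deprotonate the two alcohols) installs the acyl unit for the next aldol.

Step 17
Reactants: 27 imide diol
Product: 28 (R)-4-benzyl-3-{[4-((1R,2S)-2-(ArCD-oxy)-1,3-bis(TBS-oxy)propyl)-2,6-dimethoxyphenoxy]acetyl}oxazolidin-2-one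
Conditions: TBSOTf, 2,6-lutidine, CH2Cl2, −40 to 0 °C
Reagents that add atoms: tert-butyldimethylsilyl trifluoromethanesulfonate, CC(C)(C)[Si](C)(C)OS(=O)(=O)C(F)(F)F
Why: Silylation of both alcohols so that they neither consume Bu2BOTf nor react in the second Mitsunobu step; the silyl ethers are later removed by fluoride without acid.

Step 18
Reactants: 29 vanillin
Product: 30 4-formyl-2-methoxyphenyl pivalate
Conditions: PivCl, Et3N, DMAP (cat.), CH2Cl2, 0 °C to rt
Reagents that add atoms: pivaloyl chloride, CC(C)(C)C(Cl)=O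
Why: Phenol acylation, for the same reasons as in step 5.

Step 19
Reactants: 28 bis-TBS imide; 30 4-formyl-2-methoxyphenyl pivalate
Product: 33 threo aldol adduct of 28 with (2R,3S)-3-hydroxy-3-(3-methoxy-4-pivaloyloxyphenyl)propanoyl chain, via dibutylboron enolate 31 (not isolated), via dibutylboron aldolate 32 (not isolated)
Conditions: Bu2BOTf, iPr2NEt, CH2Cl2, −78 to 0 °C; 30, −78 to 0 °C; then pH 7 phosphate buffer, MeOH, H2O2, 0 °C
Reagents that add atoms: none
Why: Evans syn aldol as in step 13: the (R)-auxiliary sets the ether carbon of the last unit (2R) and gives the threo carbinol (3S).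

Step 20
Reactants: 33 threo aldol adduct
Product: 34 erythro chloroacetate of 33 with (2R,3R) configuration
Conditions: ClCH2CO2H, PPh3, DIAD, THF, 0 °C to rt
Reagents that add atoms: chloroacetic acid, OC(=O)CCl
Why: Mitsunobu esterification with SN2 inversion of the benzylic carbinol (3S to 3R), as in step 14.

Step 21
Reactants: 34 erythro chloroacetate
Product: 35 ring A phenol with free erythro diol of the last unit and silyl ethers on the other three hydroxyls
Conditions: LiBH4, MeOH, THF, −20 °C to rt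
Reagents that add atoms: none
Why: Hydride reduction as in step 15 cleaves chloroacetate, auxiliary and aryl pivalate in that order and frees the (1R,2S) terminal unit without touching the silyl ethers or the aryl bromide.

Step 22
Reactants: 35 tris-silyl ether
Product: 36 5-bromo analogue of the target with all hydroxyls free
Conditions: Bu4NF, AcOH, THF, rt
Reagents that add atoms: none
Why: Fluoride-mediated cleavage of the TBDPS and the two TBS ethers under buffered, near-neutral conditions that should not ionise the p-hydroxybenzylic alcohol of ring A.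

Step 23
Reactants: 36 5-bromo analogue of the target
Product: 38 target CNP0192639.1, via diethyl acetal 37 (not isolated)
Conditions: (E)-(EtO)2CHCH=CHB(pin), PdCl2(dppf) (5 mol%), K2CO3, 1,4-dioxane/H2O, 70 °C; then PPTS, acetone/H2O, rt
Reagents that add atoms: (E)-2-(3,3-diethoxyprop-1-en-1-yl)-4,4,5,5-tetramethyl-1,3,2-dioxaborolane, CCOC(OCC)/C=C/B1OC(C)(C)C(C)(C)O1; water, O
Why: Suzuki–Miyaura coupling of the aryl bromide with the (E)-alkenylboronate retains the alkene geometry and tolerates the free hydroxyls and phenol; the allylic acetal is then hydrolysed by a weak acid that leaves the benzylic alcohols alone.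

Compound list
1 | 5-bromo-2-hydroxy-3-methoxybenzaldehyde | COc1cc(Br)cc(C=O)c1O | starting material
2 | 2-(allyloxy)-5-bromo-3-methoxybenzaldehyde | COc1cc(Br)cc(C=O)c1OCC=C | intermediate
3 | 1-(allyloxy)-4-bromo-2-methoxy-6-(2-methoxyethenyl)benzene, E/Z mixture | COC=Cc1cc(Br)cc(OC)c1OCC=C | intermediate
4 | 2-[2-(allyloxy)-5-bromo-3-methoxyphenyl]acetaldehyde | COc1cc(Br)cc(CC=O)c1OCC=C | intermediate
5 | 2-[2-(allyloxy)-5-bromo-3-methoxyphenyl]acetic acid | COc1cc(Br)cc(CC(=O)O)c1OCC=C | intermediate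
6 | (R)-4-benzyloxazolidin-2-one | O=C1N[C@H](Cc2ccccc2)CO1 | starting material
7 | 2-[2-(allyloxy)-5-bromo-3-methoxyphenyl]acetic pivalic anhydride | COc1cc(Br)cc(CC(=O)OC(=O)C(C)(C)C)c1OCC=C | intermediate
8 | (R)-3-{[2-(allyloxy)-5-bromo-3-methoxyphenyl]acetyl}-4-benzyloxazolidin-2-one | COc1cc(Br)cc(CC(=O)N2[C@H](Cc3ccccc3)COC2=O)c1OCC=C | intermediate
9 | syringaldehyde (4-hydroxy-3,5-dimethoxybenzaldehyde) | COc1cc(C=O)cc(OC)c1O | starting material
10 | 4-formyl-2,6-dimethoxyphenyl pivalate | COc1cc(C=O)cc(OC)c1OC(=O)C(C)(C)C | intermediate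
11 | (Z)-dibutylboron enolate of 8 | COc1cc(Br)cc(/C=C(/N2[C@H](Cc3ccccc3)COC2=O)OB(CCCC)CCCC)c1OCC=C | intermediate
12 | O-dibutylboryl aldolate of 13 | O=C(N1[C@H](Cc2ccccc2)COC1=O)[C@H](c3cc(Br)cc(OC)c3OCC=C)[C@@H](OB(CCCC)CCCC)c4cc(OC)c(OC(=O)C(C)(C)C)c(OC)c4 | intermediate
13 | (R)-4-benzyl-3-[(2R,3R)-2-(2-allyloxy-5-bromo-3-methoxyphenyl)-3-hydroxy-3-(3,5-dimethoxy-4-pivaloyloxyphenyl)propanoyl]oxazolidin-2-one | O=C(N1[C@H](Cc2ccccc2)COC1=O)[C@H](c3cc(Br)cc(OC)c3OCC=C)[C@@H](O)c4cc(OC)c(OC(=O)C(C)(C)C)c(OC)c4 | intermediate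
14 | 4-[(1R,2S)-2-(2-allyloxy-5-bromo-3-methoxyphenyl)-1,3-dihydroxypropyl]-2,6-dimethoxyphenol | OC[C@H](c1cc(Br)cc(OC)c1OCC=C)[C@@H](O)c2cc(OC)c(O)c(OC)c2 | intermediate
15 | 4-[(1R,2S)-2-(2-allyloxy-5-bromo-3-methoxyphenyl)-3-(tert-butyldiphenylsilyloxy)-1-hydroxypropyl]-2,6-dimethoxyphenol | CC(C)(C)[Si](c1ccccc1)(c2ccccc2)OC[C@H](c3cc(Br)cc(OC)c3OCC=C)[C@@H](O)c4cc(OC)c(O)c(OC)c4 | intermediate
16 | 4-[(1R,2S)-2-(5-bromo-2-hydroxy-3-methoxyphenyl)-3-(tert-butyldiphenylsilyloxy)-1-hydroxypropyl]-2,6-dimethoxyphenol | CC(C)(C)[Si](c1ccccc1)(c2ccccc2)OC[C@H](c3cc(Br)cc(OC)c3O)[C@@H](O)c4cc(OC)c(O)c(OC)c4 | intermediate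
17 | 4-[(2S)-2-(5-bromo-2-hydroxy-3-methoxyphenyl)-3-(tert-butyldiphenylsilyloxy)propylidene]-2,6-dimethoxycyclohexa-2,5-dien-1-one | CC(C)(C)[Si](c1ccccc1)(c2ccccc2)OC[C@H](c3cc(Br)cc(OC)c3O)C=C4C=C(OC)C(=O)C(OC)=C4 | intermediate
18 | 4-[(2R,3S)-5-bromo-3-(tert-butyldiphenylsilyloxymethyl)-7-methoxy-2,3-dihydrobenzofuran-2-yl]-2,6-dimethoxyphenol | COc1cc([C@@H]2Oc3c(OC)cc(Br)cc3[C@H]2CO[Si](c4ccccc4)(c5ccccc5)C(C)(C)C)cc(OC)c1O | intermediate
19 | lithium salt (N-lithio derivative) of (R)-4-benzyloxazolidin-2-one | [Li]N1[C@H](Cc2ccccc2)COC1=O | intermediate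
20 | (R)-4-benzyl-3-(bromoacetyl)oxazolidin-2-one | O=C(CBr)N1[C@H](Cc2ccccc2)COC1=O | intermediate
21 | (R)-4-benzyl-3-[(ArCD-oxy)acetyl]oxazolidin-2-one | COc1cc([C@@H]2Oc3c(OC)cc(Br)cc3[C@H]2CO[Si](c4ccccc4)(c5ccccc5)C(C)(C)C)cc(OC)c1OCC(=O)N6[C@H](Cc7ccccc7)COC6=O | intermediate
22 | (Z)-dibutylboron enolate of 21 | COc1cc([C@@H]2Oc3c(OC)cc(Br)cc3[C@H]2CO[Si](c4ccccc4)(c5ccccc5)C(C)(C)C)cc(OC)c1O/C=C(/N6[C@H](Cc7ccccc7)COC6=O)OB(CCCC)CCCC | intermediate
23 | O-dibutylboryl aldolate of 24 | COc1cc([C@@H]2Oc3c(OC)cc(Br)cc3[C@H]2CO[Si](c4ccccc4)(c5ccccc5)C(C)(C)C)cc(OC)c1O[C@@H](C(=O)N6[C@H](Cc7ccccc7)COC6=O)[C@@H](OB(CCCC)CCCC)c8cc(OC)c(OC(=O)C(C)(C)C)c(OC)c8 | intermediate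
24 | (R)-4-benzyl-3-[(2R,3S)-2-(ArCD-oxy)-3-hydroxy-3-(3,5-dimethoxy-4-pivaloyloxyphenyl)propanoyl]oxazolidin-2-one (threo) | COc1cc([C@@H]2Oc3c(OC)cc(Br)cc3[C@H]2CO[Si](c4ccccc4)(c5ccccc5)C(C)(C)C)cc(OC)c1O[C@@H](C(=O)N6[C@H](Cc7ccccc7)COC6=O)[C@@H](O)c8cc(OC)c(OC(=O)C(C)(C)C)c(OC)c8 | intermediate
25 | (R)-4-benzyl-3-[(2R,3R)-2-(ArCD-oxy)-3-(chloroacetoxy)-3-(3,5-dimethoxy-4-pivaloyloxyphenyl)propanoyl]oxazolidin-2-one (erythro) | COc1cc([C@@H]2Oc3c(OC)cc(Br)cc3[C@H]2CO[Si](c4ccccc4)(c5ccccc5)C(C)(C)C)cc(OC)c1O[C@@H](C(=O)N6[C@H](Cc7ccccc7)COC6=O)[C@H](OC(=O)CCl)c8cc(OC)c(OC(=O)C(C)(C)C)c(OC)c8 | intermediate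
26 | (1R,2S)-2-(ArCD-oxy)-1-(4-hydroxy-3,5-dimethoxyphenyl)propane-1,3-diol | COc1cc([C@@H]2Oc3c(OC)cc(Br)cc3[C@H]2CO[Si](c4ccccc4)(c5ccccc5)C(C)(C)C)cc(OC)c1O[C@@H](CO)[C@H](O)c6cc(OC)c(O)c(OC)c6 | intermediate
27 | (R)-4-benzyl-3-{[4-((1R,2S)-2-(ArCD-oxy)-1,3-dihydroxypropyl)-2,6-dimethoxyphenoxy]acetyl}oxazolidin-2-one | COc1cc([C@@H]2Oc3c(OC)cc(Br)cc3[C@H]2CO[Si](c4ccccc4)(c5ccccc5)C(C)(C)C)cc(OC)c1O[C@@H](CO)[C@H](O)c6cc(OC)c(OCC(=O)N7[C@H](Cc8ccccc8)COC7=O)c(OC)c6 | intermediate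
28 | (R)-4-benzyl-3-{[4-((1R,2S)-2-(ArCD-oxy)-1,3-bis(tert-butyldimethylsilyloxy)propyl)-2,6-dimethoxyphenoxy]acetyl}oxazolidin-2-one | COc1cc([C@@H]2Oc3c(OC)cc(Br)cc3[C@H]2CO[Si](c4ccccc4)(c5ccccc5)C(C)(C)C)cc(OC)c1O[C@@H](CO[Si](C)(C)C(C)(C)C)[C@H](O[Si](C)(C)C(C)(C)C)c6cc(OC)c(OCC(=O)N7[C@H](Cc8ccccc8)COC7=O)c(OC)c6 | intermediate
29 | vanillin (4-hydroxy-3-methoxybenzaldehyde) | COc1cc(C=O)ccc1O | starting material
30 | 4-formyl-2-methoxyphenyl pivalate | COc1cc(C=O)ccc1OC(=O)C(C)(C)C | intermediate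
31 | (Z)-dibutylboron enolate of 28 | COc1cc([C@@H]2Oc3c(OC)cc(Br)cc3[C@H]2CO[Si](c4ccccc4)(c5ccccc5)C(C)(C)C)cc(OC)c1O[C@@H](CO[Si](C)(C)C(C)(C)C)[C@H](O[Si](C)(C)C(C)(C)C)c6cc(OC)c(O/C=C(/N7[C@H](Cc8ccccc8)COC7=O)OB(CCCC)CCCC)c(OC)c6 | intermediate
32 | O-dibutylboryl aldolate of 33 | COc1cc([C@@H]2Oc3c(OC)cc(Br)cc3[C@H]2CO[Si](c4ccccc4)(c5ccccc5)C(C)(C)C)cc(OC)c1O[C@@H](CO[Si](C)(C)C(C)(C)C)[C@H](O[Si](C)(C)C(C)(C)C)c6cc(OC)c(O[C@@H](C(=O)N7[C@H](Cc8ccccc8)COC7=O)[C@@H](OB(CCCC)CCCC)c9ccc(OC(=O)C(C)(C)C)c(OC)c9)c(OC)c6 | intermediate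
33 | threo aldol adduct: 28 in which the OCH2C(=O) group has become (2R,3S)-OCH[C(=O)-oxazolidinone]CH(OH)(3-methoxy-4-pivaloyloxyphenyl) | COc1cc([C@@H]2Oc3c(OC)cc(Br)cc3[C@H]2CO[Si](c4ccccc4)(c5ccccc5)C(C)(C)C)cc(OC)c1O[C@@H](CO[Si](C)(C)C(C)(C)C)[C@H](O[Si](C)(C)C(C)(C)C)c6cc(OC)c(O[C@@H](C(=O)N7[C@H](Cc8ccccc8)COC7=O)[C@@H](O)c9ccc(OC(=O)C(C)(C)C)c(OC)c9)c(OC)c6 | intermediate
34 | erythro chloroacetate of 33, (2R,3R) | COc1cc([C@@H]2Oc3c(OC)cc(Br)cc3[C@H]2CO[Si](c4ccccc4)(c5ccccc5)C(C)(C)C)cc(OC)c1O[C@@H](CO[Si](C)(C)C(C)(C)C)[C@H](O[Si](C)(C)C(C)(C)C)c6cc(OC)c(O[C@@H](C(=O)N7[C@H](Cc8ccccc8)COC7=O)[C@H](OC(=O)CCl)c9ccc(OC(=O)C(C)(C)C)c(OC)c9)c(OC)c6 | intermediate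
35 | (1R,2S)-2-{4-[(1R,2S)-2-(ArCD-oxy)-1,3-bis(tert-butyldimethylsilyloxy)propyl]-2,6-dimethoxyphenoxy}-1-(4-hydroxy-3-methoxyphenyl)propane-1,3-diol | COc1cc([C@@H]2Oc3c(OC)cc(Br)cc3[C@H]2CO[Si](c4ccccc4)(c5ccccc5)C(C)(C)C)cc(OC)c1O[C@@H](CO[Si](C)(C)C(C)(C)C)[C@H](O[Si](C)(C)C(C)(C)C)c6cc(OC)c(O[C@@H](CO)[C@H](O)c7ccc(O)c(OC)c7)c(OC)c6 | intermediate
36 | (1R,2S)-2-{4-[(1R,2S)-2-{4-[(2R,3S)-5-bromo-3-(hydroxymethyl)-7-methoxy-2,3-dihydrobenzofuran-2-yl]-2,6-dimethoxyphenoxy}-1,3-dihydroxypropyl]-2,6-dimethoxyphenoxy}-1-(4-hydroxy-3-methoxyphenyl)propane-1,3-diol | COc1cc([C@@H]2Oc3c(OC)cc(Br)cc3[C@H]2CO)cc(OC)c1O[C@@H](CO)[C@H](O)c4cc(OC)c(O[C@@H](CO)[C@H](O)c5ccc(O)c(OC)c5)c(OC)c4 | intermediate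
37 | diethyl acetal of the target: 36 with Br replaced by (E)-CH=CH-CH(OEt)2 | COc1cc([C@@H]2Oc3c(OC)cc(/C=C/C(OCC)OCC)cc3[C@H]2CO)cc(OC)c1O[C@@H](CO)[C@H](O)c4cc(OC)c(O[C@@H](CO)[C@H](O)c5ccc(O)c(OC)c5)c(OC)c4 | intermediate
38 | CNP0192639.1: 36 with Br replaced by (E)-CH=CH-CHO | COc1cc([C@@H](O)[C@H](CO)Oc2c(OC)cc([C@@H](O)[C@H](CO)Oc3c(OC)cc([C@@H]4Oc5c(OC)cc(/C=C/C=O)cc5[C@H]4CO)cc3OC)cc2OC)ccc1O | target

Total step count: 23. Longest linear sequence: 20 steps (steps 1–4, 6–10, 12–17, 19–23); steps 5, 11 and 18 prepare side components.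

Steps most likely to fail

Step 10 (key step). What may go wrong: the quinone methide may lose the C3 proton and tautomerise to a stilbene, which destroys the C3 stereocentre, or the phenol may add with poor facial selectivity. The fallback closes the ring by SN2 with no methide; it sets out from 13 and comes back at 18. NaBH4 in THF/H2O at 0 °C should remove the auxiliary but keep the hindered aryl pivalate, giving 4-[(1R,2S)-2-(2-allyloxy-5-bromo-3-methoxyphenyl)-1,3-dihydroxypropyl]-2,6-dimethoxyphenyl pivalate F1. TBDPSCl/imidazole gives its primary silyl ether F2. A Mitsunobu reaction with chloroacetic acid inverts C1 and gives the (1S,2S)-chloroacetate F3. Pd(PPh3)4, K2CO3 and MeOH at 0 °C take off the allyl group and the chloroacetate while the pivalate stays, giving the (1S,2S)-alcohol with a free ring D phenol F4. PPh3/DIAD then closes the ring by intramolecular Mitsunobu etherification with inversion at C1, which gives the trans-(2R,3S)-dihydrobenzofuran pivalate F5. K2CO3/MeOH at rt cleaves the pivalate to 18. With the ring C oxygen acylated throughout, no quinone methide can form, and the trans geometry follows from the configuration of the carbinol.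

Step 14 (the same hazard exists in step 20). What may go wrong: the alkoxyphosphonium may undergo β-elimination to the 2-aryloxycinnamoyl imide, or ionise and lose configuration, instead of clean SN2 substitution. The fallback moves the inversion behind the reductive cleavage; it sets out from 24 and comes back at 28. NaBH4 in THF/H2O at 0 °C removes the auxiliary and keeps the aryl pivalate, giving the threo diol 4-[(1S,2S)-2-(ArCD-oxy)-1,3-dihydroxypropyl]-2,6-dimethoxyphenyl pivalate F6. TBSCl/imidazole gives the primary TBS ether F7. A Mitsunobu reaction with chloroacetic acid on this substrate, which has no acidic α-hydrogen, gives the erythro (1R,2S)-chloroacetate F8. K2CO3/MeOH (0 °C, then rt) cleaves first the chloroacetate and then the pivalate, giving the erythro phenol with a free benzylic alcohol F9. Alkylation with 20 (K2CO3, acetone) gives the imide F10. TBSOTf/2,6-lutidine silylates the benzylic alcohol and returns to 28.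

Step 15 (the same hazard exists in step 21). What may go wrong: if the aryl pivalate is cleaved before the chloroacetate, the p-oxidobenzyl ester expels chloroacetate and the resulting quinone methide is reduced by hydride, which removes the benzylic oxygen. The fallback removes the two esters in separate operations; it sets out from 25 and comes back at 26. Thiourea/NaHCO3 in EtOH at 50 °C removes only the chloroacetyl group and gives the erythro β-hydroxy imide (R)-4-benzyl-3-[(2R,3R)-2-(ArCD-oxy)-3-hydroxy-3-(3,5-dimethoxy-4-pivaloyloxyphenyl)propanoyl]oxazolidin-2-one F11. Its LiBH4 reduction, with the benzylic alkoxide already in place, then gives 26.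

Further compounds
F1 | step 10 | 4-[(1R,2S)-2-(2-allyloxy-5-bromo-3-methoxyphenyl)-1,3-dihydroxypropyl]-2,6-dimethoxyphenyl pivalate | OC[C@H](c1cc(Br)cc(OC)c1OCC=C)[C@@H](O)c2cc(OC)c(OC(=O)C(C)(C)C)c(OC)c2
F2 | step 10 | 4-[(1R,2S)-2-(2-allyloxy-5-bromo-3-methoxyphenyl)-3-(tert-butyldiphenylsilyloxy)-1-hydroxypropyl]-2,6-dimethoxyphenyl pivalate | CC(C)(C)[Si](c1ccccc1)(c2ccccc2)OC[C@H](c3cc(Br)cc(OC)c3OCC=C)[C@@H](O)c4cc(OC)c(OC(=O)C(C)(C)C)c(OC)c4
F3 | step 10 | 4-[(1S,2S)-2-(2-allyloxy-5-bromo-3-methoxyphenyl)-3-(tert-butyldiphenylsilyloxy)-1-(chloroacetoxy)propyl]-2,6-dimethoxyphenyl pivalate | CC(C)(C)[Si](c1ccccc1)(c2ccccc2)OC[C@H](c3cc(Br)cc(OC)c3OCC=C)[C@H](OC(=O)CCl)c4cc(OC)c(OC(=O)C(C)(C)C)c(OC)c4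
F4 | step 10 | 4-[(1S,2S)-2-(5-bromo-2-hydroxy-3-methoxyphenyl)-3-(tert-butyldiphenylsilyloxy)-1-hydroxypropyl]-2,6-dimethoxyphenyl pivalate | CC(C)(C)[Si](c1ccccc1)(c2ccccc2)OC[C@H](c3cc(Br)cc(OC)c3O)[C@H](O)c4cc(OC)c(OC(=O)C(C)(C)C)c(OC)c4
F5 | step 10 | 4-[(2R,3S)-5-bromo-3-(tert-butyldiphenylsilyloxymethyl)-7-methoxy-2,3-dihydrobenzofuran-2-yl]-2,6-dimethoxyphenyl pivalate | COc1cc([C@@H]2Oc3c(OC)cc(Br)cc3[C@H]2CO[Si](c4ccccc4)(c5ccccc5)C(C)(C)C)cc(OC)c1OC(=O)C(C)(C)C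
F6 | step 14 | 4-[(1S,2S)-2-(ArCD-oxy)-1,3-dihydroxypropyl]-2,6-dimethoxyphenyl pivalate | COc1cc([C@@H]2Oc3c(OC)cc(Br)cc3[C@H]2CO[Si](c4ccccc4)(c5ccccc5)C(C)(C)C)cc(OC)c1O[C@@H](CO)[C@@H](O)c6cc(OC)c(OC(=O)C(C)(C)C)c(OC)c6
F7 | step 14 | 4-[(1S,2S)-2-(ArCD-oxy)-3-(tert-butyldimethylsilyloxy)-1-hydroxypropyl]-2,6-dimethoxyphenyl pivalate | COc1cc([C@@H]2Oc3c(OC)cc(Br)cc3[C@H]2CO[Si](c4ccccc4)(c5ccccc5)C(C)(C)C)cc(OC)c1O[C@@H](CO[Si](C)(C)C(C)(C)C)[C@@H](O)c6cc(OC)c(OC(=O)C(C)(C)C)c(OC)c6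
F8 | step 14 | 4-[(1R,2S)-2-(ArCD-oxy)-3-(tert-butyldimethylsilyloxy)-1-(chloroacetoxy)propyl]-2,6-dimethoxyphenyl pivalate | COc1cc([C@@H]2Oc3c(OC)cc(Br)cc3[C@H]2CO[Si](c4ccccc4)(c5ccccc5)C(C)(C)C)cc(OC)c1O[C@@H](CO[Si](C)(C)C(C)(C)C)[C@H](OC(=O)CCl)c6cc(OC)c(OC(=O)C(C)(C)C)c(OC)c6
F9 | step 14 | 4-[(1R,2S)-2-(ArCD-oxy)-3-(tert-butyldimethylsilyloxy)-1-hydroxypropyl]-2,6-dimethoxyphenol | COc1cc([C@@H]2Oc3c(OC)cc(Br)cc3[C@H]2CO[Si](c4ccccc4)(c5ccccc5)C(C)(C)C)cc(OC)c1O[C@@H](CO[Si](C)(C)C(C)(C)C)[C@H](O)c6cc(OC)c(O)c(OC)c6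
F10 | step 14 | (R)-4-benzyl-3-{[4-((1R,2S)-2-(ArCD-oxy)-3-(tert-butyldimethylsilyloxy)-1-hydroxypropyl)-2,6-dimethoxyphenoxy]acetyl}oxazolidin-2-one | COc1cc([C@@H]2Oc3c(OC)cc(Br)cc3[C@H]2CO[Si](c4ccccc4)(c5ccccc5)C(C)(C)C)cc(OC)c1O[C@@H](CO[Si](C)(C)C(C)(C)C)[C@H](O)c6cc(OC)c(OCC(=O)N7[C@H](Cc8ccccc8)COC7=O)c(OC)c6
F11 | step 15 | (R)-4-benzyl-3-[(2R,3R)-2-(ArCD-oxy)-3-hydroxy-3-(3,5-dimethoxy-4-pivaloyloxyphenyl)propanoyl]oxazolidin-2-one | COc1cc([C@@H]2Oc3c(OC)cc(Br)cc3[C@H]2CO[Si](c4ccccc4)(c5ccccc5)C(C)(C)C)cc(OC)c1O[C@@H](C(=O)N6[C@H](Cc7ccccc7)COC6=O)[C@H](O)c8cc(OC)c(OC(=O)C(C)(C)C)c(OC)c8
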